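## Plan

1. Retrosynthesis (indane numbering: ring A = C1, C2, C3, C3a, C7a; ring B = C3a, C4, C5, C6, C7, C7a; β = face of H‑3a). The C5 angelate/C6 hydroxyl pair goes back to a 5α,6α‑epoxide, the C2 acetate and C1 ethylidene to a C1 ketone, and ring B is then cut at C3a–C4 and C7–C7a.
2. Enabling feature: ring B carries an exocyclic methylidene on C4 next to ring‑fusion carbon C3a and a masked C5=C6 alkene, and ring A has a carbon (C1) next to C7a that can be a ketone. This is the retron of a [4+2] cycloaddition of a vinylallene with cyclopent‑2‑enone.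
3. Forward: the vinylallene is assembled, ring B is closed onto the intact cyclopentenone in one step, ring A is then elaborated (C2–O, C7a epimerisation, C1 ethylidene, C2 acetate), and ring B is oxidised last.
4. Stereochemistry: C3a, C7 and C7a come from the catalyst‑controlled endo cycloaddition, and C7a is then inverted by equilibration to the trans fusion. C2 comes from convex‑face hydroxylation followed by Mitsunobu inversion, and the Z‑ethylidene from a Wittig reaction on the α‑silyloxy ketone. C5 and C6 come from catalyst‑controlled epoxidation and anti opening.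

Key step: step 3

Assumption: the facial sense of the chiral catalysts in steps 3 and 10 is assigned by analogy with simpler substrates; if the opposite sense is found, the enantiomeric catalyst is used.

## Route

Step 1
Reactants: 1 3‑methylbut‑1‑yne
Product: 2 (E)‑(3‑methylbut‑1‑en‑1‑yl)boronic acid
Conditions: catecholborane, Cy2BH (5 mol %), THF, 25 °C, sealed; then H2O, 25 °C
Reagents that add atoms: catecholborane ([H]B1Oc2ccccc2O1); water (O)
Why: Syn, anti‑Markovnikov hydroboration of the terminal alkyne gives the E‑alkenylboronate, which water hydrolyses to the boronic acid (alkyne hydroboration).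

Step 2
Reactants: 2 (E)‑(3‑methylbut‑1‑en‑1‑yl)boronic acid; 3 methyl prop‑2‑yn‑1‑yl carbonate
Product: 4 (4E)‑6‑methylhepta‑1,2,4‑triene
Conditions: Pd(PPh3)4 (3 mol %, zerovalent palladium), THF, 50 °C; distillation
Reagents that add atoms: none
Why: Anti‑SN2′ ionisation of the propargylic carbonate with loss of CO2 gives an allenylpalladium methoxide, which transmetalates with the boronic acid under neutral conditions and reductively eliminates to the terminal allene with the E‑alkene retained (Suzuki–Miyaura‑type allene synthesis from propargylic carbonates).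

Step 3
Reactants: 4 (4E)‑6‑methylhepta‑1,2,4‑triene; 5 cyclopent‑2‑en‑1‑one
Product: 6 (3aR,7R,7aR)‑4‑methylidene‑7‑(propan‑2‑yl)‑2,3,3a,4,7,7a‑hexahydro‑1H‑inden‑1‑one (cis‑fused; H‑3a, H‑7a and H‑7 all β)
Conditions: (R)‑3,3‑diphenyl‑1‑(o‑tolyl)tetrahydro‑1H,3H‑pyrrolo[1,2‑c][1,3,2]oxazaborole (20 mol %), Tf2NH (18 mol %), CH2Cl2, −78 → −40 °C
Reagents that add atoms: none
Why: The cationic boron Lewis acid binds the enone carbonyl and lowers its LUMO, and the s‑cis diene made of the internal allene π bond and the E‑alkene of 4 adds in a concerted, asynchronous, suprafacial [4+2] cycloaddition; the closest precedents are Lewis‑acid‑promoted Diels–Alder reactions of vinylallenes with enones and oxazaborolidinium‑catalysed Diels–Alder reactions of 2‑cycloalkenones. Ring B is closed by this intermolecular [4+2] mode across C3a=C7a of the intact cyclopentenone, while the orthogonal terminal π bond of the allene is untouched and emerges as the C4 methylidene. The unhindered sp carbon should bond to the enone β‑carbon (C3a–C4 leading), because the developing positive charge is then an allyl cation ending at the isopropyl‑bearing carbon, which therefore bonds to the α‑carbon (C7–C7a). C3a and C7a are cis because both bonds form on one face of the cis‑enone; C7 is set relative to them by the endo transition state and the E geometry of the diene (H‑7 cis to H‑7a); the absolute configuration is set by shielding of one enone face by the catalyst. The step needs one regiochemistry, endo over exo and one π‑face; these are secured by the polarisation described, by the compact Lewis‑acid‑bound endo transition state at low temperature, and by the chiral ligand. The s‑cis conformer is easily reached because the allene terminus has no inside substituent.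

Step 4
Reactants: 6 cis‑fused ketone
Product: 8 (2R,3aR,7R,7aR)‑2‑hydroxy‑4‑methylidene‑7‑(propan‑2‑yl)‑2,3,3a,4,7,7a‑hexahydro‑1H‑inden‑1‑one (cis‑fused, 2β‑OH), via potassium enolate 7 (not isolated)
Conditions: KN(SiMe3)2, THF, −78 °C; then 2‑(phenylsulfonyl)‑3‑phenyloxaziridine, −78 °C; aq NH4Cl
Reagents that add atoms: 2‑(phenylsulfonyl)‑3‑phenyloxaziridine (O=S(=O)(c1ccccc1)N1OC1c1ccccc1)
Why: Kinetic deprotonation occurs at the C2 methylene and not at the hindered C7a methine, and the oxaziridine should transfer oxygen to the convex β face of the cis‑fused enolate because ring B covers the α face (Davis enolate hydroxylation).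

Step 5
Reactants: 8 cis‑fused 2β‑hydroxy ketone
Product: 9 (2R,3aR,7R,7aR)‑2‑[(tert‑butyldimethylsilyl)oxy]‑4‑methylidene‑7‑(propan‑2‑yl)‑2,3,3a,4,7,7a‑hexahydro‑1H‑inden‑1‑one (cis‑fused)
Conditions: TBSCl, imidazole, DMF, 25 °C
Reagents that add atoms: tert‑butyldimethylsilyl chloride (CC(C)(C)[Si](C)(C)Cl)
Why: Silylation of the secondary alcohol blocks α‑ketol isomerisation and supplies the α‑alkoxy ketone needed for the olefination (silyl ether formation).

Step 6
Reactants: 9 cis‑fused silyloxy ketone
Product: 10 (2R,3aR,7R,7aS)‑2‑[(tert‑butyldimethylsilyl)oxy]‑4‑methylidene‑7‑(propan‑2‑yl)‑2,3,3a,4,7,7a‑hexahydro‑1H‑inden‑1‑one (trans‑fused, H‑7a α)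
Conditions: DBU (0.3 equiv), toluene, 40 °C
Reagents that add atoms: none
Why: Reversible enolisation towards C7a equilibrates the ring fusion, and the trans isomer is expected to predominate because the half‑chair cyclohexene (C3a–C7a torsion near 60°) accommodates a trans‑fused five‑membered ring and the acyl carbon leaves its 1,2‑cis relationship to the isopropyl group; C2–H (concave face, oxygen‑bearing carbon) should be removed more slowly, and recovered 9 is resubmitted (thermodynamic epimerisation α to a ketone).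

Step 7
Reactants: 10 trans‑fused silyloxy ketone
Product: 11 (1Z,2R,3aR,7R,7aS)‑tert‑butyl{[1‑ethylidene‑4‑methylidene‑7‑(propan‑2‑yl)‑2,3,3a,4,7,7a‑hexahydro‑1H‑inden‑2‑yl]oxy}dimethylsilane
Conditions: EtPPh3Br, KN(SiMe3)2, THF, 0 °C; then 10, −78 → 25 °C
Reagents that add atoms: ethyltriphenylphosphonium bromide (CC[P+](c1ccccc1)(c1ccccc1)c1ccccc1.[Br-])
Why: Wittig olefination of an α‑alkoxy ketone with a non‑stabilised ylide places the ylide methyl cis to the oxygenated carbon, which here is also the side away from C7 and its isopropyl group, so the Z‑ethylidene should result; the trans fusion is the expected thermodynamic one and should survive the basic medium.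

Step 8
Reactants: 11 silyl ether
Product: 12 (1Z,2R,3aR,7R,7aS)‑1‑ethylidene‑4‑methylidene‑7‑(propan‑2‑yl)‑2,3,3a,4,7,7a‑hexahydro‑1H‑inden‑2‑ol (2β‑OH)
Conditions: Bu4NF, THF, 0 → 25 °C
Reagents that add atoms: none
Why: Fluoride cleaves the Si–O bond without touching the alkenes or the stereocentres (desilylation).

Step 9
Reactants: 12 2β‑allylic alcohol
Product: 13 (1Z,2S,3aR,7R,7aS)‑1‑ethylidene‑4‑methylidene‑7‑(propan‑2‑yl)‑2,3,3a,4,7,7a‑hexahydro‑1H‑inden‑2‑yl acetate (2α‑OAc)
Conditions: AcOH, PPh3, DIAD, toluene, 0 → 25 °C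
Reagents that add atoms: acetic acid (CC(=O)O)
Why: The alkoxyphosphonium ion of the 2β‑alcohol is displaced by acetate with inversion (SN2), which installs the acetate and corrects C2 in one operation (Mitsunobu reaction).

Step 10
Reactants: 13 diene acetate
Product: 14 5α,6α‑epoxide of 13 (oxirane oxygen on the α face, cis to the isopropyl group and to H‑7a)
Conditions: (R,R)‑[N,N′‑bis(3,5‑di‑tert‑butylsalicylidene)cyclohexane‑1,2‑diaminato]manganese chloride (5 mol %, trivalent manganese), NMO, mCPBA, CH2Cl2, −78 °C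
Reagents that add atoms: 3‑chloroperoxybenzoic acid (O=C(OO)c1cccc(Cl)c1)
Why: The manganese‑oxo species should react fastest with the conjugated cis‑disubstituted C5=C6 bond (1,1‑disubstituted and isolated trisubstituted alkenes are poor substrates), and since the two faces of the substrate are nearly equivalent (equatorial isopropyl, one axial hydrogen on each face) the catalyst should select the face; the (R,R) complex is chosen by analogy with indene and cis‑β‑methylstyrene to give the α‑oxide (Jacobsen–Katsuki epoxidation).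

Step 11
Reactants: 14 5α,6α‑epoxide; 15 angelic acid ((2Z)‑2‑methylbut‑2‑enoic acid)
Product: 16 (1Z,2S,3aR,5S,6S,7S,7aR)‑2‑(acetyloxy)‑1‑ethylidene‑6‑hydroxy‑4‑methylidene‑7‑(propan‑2‑yl)octahydro‑1H‑inden‑5‑yl (2Z)‑2‑methylbut‑2‑enoate (target)
Conditions: 15 (5 equiv), Cs2CO3 (0.2 equiv), DMF, 50 °C
Reagents that add atoms: none
Why: Attack of angelate on the vinyl epoxide at the allylic carbon C5 from the β face is both the electronically preferred and the trans‑diaxial (Fürst–Plattner) mode in the trans‑fused ring, so C5 is inverted to the β‑ester and C6 keeps its α‑oxygen as the free alcohol; the buffered carboxylate medium should avoid Z→E isomerisation of the angelate (carboxylate opening of an epoxide).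

## Compound list

1 | 3‑methylbut‑1‑yne | CC(C)C#C | starting material
2 | (E)‑(3‑methylbut‑1‑en‑1‑yl)boronic acid | CC(C)/C=C/B(O)O | intermediate
3 | methyl prop‑2‑yn‑1‑yl carbonate | C#CCOC(=O)OC | starting material
4 | (4E)‑6‑methylhepta‑1,2,4‑triene | C=C=C/C=C/C(C)C | intermediate
5 | cyclopent‑2‑en‑1‑one | O=C1C=CCC1 | starting material
6 | (3aR,7R,7aR)‑4‑methylidene‑7‑(propan‑2‑yl)‑2,3,3a,4,7,7a‑hexahydro‑1H‑inden‑1‑one, cis‑fused | C=C1[C@@H]2CCC(=O)[C@@H]2[C@H](C(C)C)C=C1 | intermediate
7 | potassium enolate of 6 (C1–O⁻, C1=C2) | C=C1[C@@H]2CC=C([O-])[C@@H]2[C@H](C(C)C)C=C1.[K+] | intermediate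
8 | (2R,3aR,7R,7aR)‑2‑hydroxy‑4‑methylidene‑7‑(propan‑2‑yl)‑2,3,3a,4,7,7a‑hexahydro‑1H‑inden‑1‑one, cis‑fused, 2β‑OH | C=C1[C@@H]2C[C@@H](O)C(=O)[C@@H]2[C@H](C(C)C)C=C1 | intermediate
9 | (2R,3aR,7R,7aR)‑2‑[(tert‑butyldimethylsilyl)oxy]‑4‑methylidene‑7‑(propan‑2‑yl)‑2,3,3a,4,7,7a‑hexahydro‑1H‑inden‑1‑one, cis‑fused | C=C1[C@@H]2C[C@@H](O[Si](C)(C)C(C)(C)C)C(=O)[C@@H]2[C@H](C(C)C)C=C1 | intermediate
10 | (2R,3aR,7R,7aS)‑2‑[(tert‑butyldimethylsilyl)oxy]‑4‑methylidene‑7‑(propan‑2‑yl)‑2,3,3a,4,7,7a‑hexahydro‑1H‑inden‑1‑one, trans‑fused | C=C1[C@@H]2C[C@@H](O[Si](C)(C)C(C)(C)C)C(=O)[C@H]2[C@H](C(C)C)C=C1 | intermediate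
11 | (1Z,2R,3aR,7R,7aS)‑tert‑butyl{[1‑ethylidene‑4‑methylidene‑7‑(propan‑2‑yl)‑2,3,3a,4,7,7a‑hexahydro‑1H‑inden‑2‑yl]oxy}dimethylsilane | C=C1[C@@H]2C[C@@H](O[Si](C)(C)C(C)(C)C)/C(=C\C)[C@H]2[C@H](C(C)C)C=C1 | intermediate
12 | (1Z,2R,3aR,7R,7aS)‑1‑ethylidene‑4‑methylidene‑7‑(propan‑2‑yl)‑2,3,3a,4,7,7a‑hexahydro‑1H‑inden‑2‑ol, 2β‑OH | C=C1[C@@H]2C[C@@H](O)/C(=C\C)[C@H]2[C@H](C(C)C)C=C1 | intermediate
13 | (1Z,2S,3aR,7R,7aS)‑1‑ethylidene‑4‑methylidene‑7‑(propan‑2‑yl)‑2,3,3a,4,7,7a‑hexahydro‑1H‑inden‑2‑yl acetate, 2α‑OAc | C=C1[C@@H]2C[C@H](OC(C)=O)/C(=C\C)[C@H]2[C@H](C(C)C)C=C1 | intermediate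
14 | 5α,6α‑epoxide of 13 | C=C1[C@@H]2C[C@H](OC(C)=O)/C(=C\C)[C@H]2[C@H](C(C)C)[C@@H]3O[C@H]13 | intermediate
15 | angelic acid, (2Z)‑2‑methylbut‑2‑enoic acid | C/C=C(/C)C(=O)O | starting material
16 | (1Z,2S,3aR,5S,6S,7S,7aR)‑2‑(acetyloxy)‑1‑ethylidene‑6‑hydroxy‑4‑methylidene‑7‑(propan‑2‑yl)octahydro‑1H‑inden‑5‑yl (2Z)‑2‑methylbut‑2‑enoate | C=C1[C@@H]2C[C@H](OC(C)=O)/C(=C\C)[C@H]2[C@H](C(C)C)[C@H](O)[C@H]1OC(=O)/C(C)=C\C | target

Total step count: 11. Longest linear sequence: 11 steps (1 → 16).

## Steps most likely to fail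

**Step 10.** The catalyst may fail to impose the α face on the C5=C6 bond, giving a mixture of epoxide epimers. The fallback sets out from 13 and comes back at 16, and it does not depend on the face of epoxidation. Diene 13 is epoxidised with the racemic form of the same manganese complex to a mixture of 14 and its 5β,6β‑epimer F1. The mixture is isomerised with Pd(PPh3)4 (THF, 0 °C) through the π‑allyl alkoxide and β‑hydride elimination to the single β,γ‑unsaturated 6‑ketone F2, which erases both epoxide stereocentres. KN(SiMe3)2 deprotonates the doubly activated C5 to the potassium dienolate F3, and the oxaziridine of step 4 should hydroxylate it on the axial β face to the 5β‑hydroxy 6‑ketone F4. Me4NBH(OAc)3 in AcOH/MeCN should then deliver hydride from the 5β‑oxygen to the β face of the carbonyl (Saksena–Evans reduction) to give the trans‑diaxial 5β,6α‑diol F5. The less hindered allylic 5‑hydroxyl of F5 is acylated with the mixed anhydride of 15 and 2,4,6‑trichlorobenzoyl chloride (Et3N, toluene, 70 °C, no DMAP) to give 16.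

**Step 3.** The strongly acidic chiral catalyst may give low enantiocontrol or may oligomerise the vinylallene. The fallback sets out from 4 and comes back at 6, with the absolute configuration taken from the chiral pool. Triene 4 is combined with commercial (S)‑4‑[(tert‑butyldimethylsilyl)oxy]cyclopent‑2‑en‑1‑one (O=C1C=C[C@@H](O[Si](C)(C)C(C)(C)C)C1) under Et2AlCl (CH2Cl2, −78 → −20 °C). The diene should add anti to the silyloxy group with the same regiochemistry and endo sense to give the 3β‑silyloxy cis adduct F6. DBU eliminates silanol to the cis‑fused enone F7, and conjugate reduction with [(Ph3P)CuH]6 gives 6.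

**Step 9.** The activated allylic alcohol may undergo SN2′ attack at the ethylidene carbon or elimination instead of clean inversion. The fallback sets out from 12 and comes back at 13, with C2 set by a reagent. Alcohol 12 is oxidised with Dess–Martin periodinane to the 2‑ketone (Z‑enone) F8. Reduction with (R)‑2‑methyl‑CBS‑oxazaborolidine and BH3·SMe2, assigned with the alkylidene‑bearing carbon as the large group, should deliver hydride to the β face and give the 2α‑alcohol F9. Acetylation (Ac2O, pyridine, DMAP) gives 13.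

## Further compounds

F1 | step 10 | 5β,6β‑epoxide of 13 (epimer of 14) | C=C1[C@@H]2C[C@H](OC(C)=O)/C(=C\C)[C@H]2[C@H](C(C)C)[C@H]3O[C@@H]13
F2 | step 10 | (1Z)‑2α‑acetoxy‑1‑ethylidene‑4‑methylidene‑7α‑(propan‑2‑yl)‑trans‑octahydroinden‑6‑one | C=C1[C@@H]2C[C@H](OC(C)=O)/C(=C\C)[C@H]2[C@H](C(C)C)C(=O)C1
F3 | step 10 | potassium dienolate of F2 (C6–O⁻, C5=C6) | C=C1[C@@H]2C[C@H](OC(C)=O)/C(=C\C)[C@H]2[C@H](C(C)C)C([O-])=C1.[K+]
F4 | step 10 | 5β‑hydroxy derivative of F2 | C=C1[C@@H]2C[C@H](OC(C)=O)/C(=C\C)[C@H]2[C@H](C(C)C)C(=O)[C@H]1O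
F5 | step 10 | 5β,6α‑diol (16 without the angeloyl group) | C=C1[C@@H]2C[C@H](OC(C)=O)/C(=C\C)[C@H]2[C@H](C(C)C)[C@H](O)[C@H]1O
F6 | step 3 | 3β‑[(tert‑butyldimethylsilyl)oxy] derivative of 6 (cis‑fused) | C=C1[C@@H]2[C@@H](O[Si](C)(C)C(C)(C)C)CC(=O)[C@@H]2[C@H](C(C)C)C=C1
F7 | step 3 | cis‑fused 2,3‑didehydro derivative of 6 (cyclopentenone) | C=C1[C@@H]2C=CC(=O)[C@@H]2[C@H](C(C)C)C=C1
F8 | step 9 | (1Z)‑1‑ethylidene‑4‑methylidene‑7α‑(propan‑2‑yl)‑trans‑1,3,3a,4,7,7a‑hexahydro‑2H‑inden‑2‑one | C=C1[C@@H]2CC(=O)/C(=C\C)[C@H]2[C@H](C(C)C)C=C1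
F9 | step 9 | 2α‑epimer of 12 | C=C1[C@@H]2C[C@H](O)/C(=C\C)[C@H]2[C@H](C(C)C)C=C1
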